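## Structural features

Eduesmine is a C2-symmetric lignan: one oxolane ring (ring A; O1, C2–C5) carries two identical 4-hydroxy-3-methoxyphenyl rings at C2 and C5 and two hydroxymethyl arms, C3a on C3 and C4a on C4. All four ring carbons are contiguous stereocentres, (2S,3S,4S,5S). C2/C3 are cis, C3/C4 trans and C4/C5 cis, so the aryl rings are trans to each other and each is cis to its neighbouring CH2OH arm. Both ring C–O bonds are benzylic ethers of para-oxygenated arenes. Acid, or a free para-phenoxide, can open them through a benzylic cation or quinone methide and reclose to the more stable aryl/arm-trans isomers, and hydrogenolysis can cleave them. The free phenols are oxidation-prone. The real difficulty is therefore stereochemical: two contra-thermodynamic cis relationships at the benzylic carbons must be made under kinetic control and then kept away from ionising conditions. The key step exploits two features: C2 is a benzylic carbon bonded to O1 with hydridic C–H bonds, and C3 bears the carboxyl-level carbon C3a, which can stabilise a carbenoid. C2–C3 is formed by insertion of a C3 rhodium carbenoid into a C2–H bond, with retention and without a cation at C2, and this closes ring A. Because of the C2 axis, C2 and C5 with their aryl rings both come from the same protected vanillin.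

## Logic of the disconnections

18 ⇒ 17. The three O–Si bonds (two aryl O–Si, one at C4a) are cut. Silyl groups on the phenols and on C4a fall in one fluoride step, so neither acid nor hydrogenolysis touches the benzylic ring C–O bonds. The demand is a buffered fluoride source, so that free phenoxide cannot open ring A through a quinone methide.

17 ⇒ 16. C3a is returned to the carboxyl level. The ester is what makes C3 a carbenoid carbon in the key step; afterwards it is only a liability, because it makes C3–H acidic. The forward reduction must therefore be prompt and faster than enolisation.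

16 ⇒ 15. The C2–C3 bond is cut and ring A is opened. This removes the ring and two stereocentres (C2, C3) and leaves an acyclic chain with only the C4/C5 pair. The forward step must select the benzylic O–CH2 bond over the C4–H hydride shift, and must put the C2 aryl cis to the ester and the ester trans to the C4 arm.

15 ⇒ 13. The C=N2 unit is removed from C3 (deacylative diazo transfer via 14). The gain is a plain ester. The demand is C-acylation of a β-branched ester enolate. The ester is tert-butyl, not methyl, for reasons that appear two paragraphs down.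

13 ⇒ 12 ⇒ 11. The C4a O–Si bond is cut, then C4a is returned to the acyl carbon of the auxiliary (C–N bond). The reduction must spare the other carboxyl group, and the new primary alkoxide must not lactonise onto it. A methyl ester would do both (competing reduction and ready γ-lactonisation); a tert-butyl ester resists both. A silyl ether is used at C4a because a benzyl-type ether there would offer the carbenoid a second activated O–CH2 group.

11 ⇒ 10 + 4. The O1–C2 ether bond is cut. This reveals a β-hydroxy imide and an aryl-methyl donor made from the same aldehyde that supplies C5. The etherification must be non-basic (retro-aldol, lactonisation) and only weakly acidic (the C5–O bond is an ionisable benzylic bond).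

10 ⇒ 8 + 2. The C4–C5 bond is cut (aldol). The C4/C5 pair of 15 and 16 is an anti-aldol pair. When the former α-arm carbon and the carbinol oxygen end in the same five-membered ring, an anti pair becomes ring-cis. A syn pair would become ring-trans and could not lead to 18. The aldol is therefore planned as an anti-selective reaction, with a chelated magnesium enolate of the (4S)-benzyl auxiliary to set 3R,4S.

8 ⇒ 5 + 6 (via 7), and 4 ⇒ 3 ⇒ 2 ⇒ 1. The N–acyl bond, the imidate C–O bond, the benzylic C–H (reduction) and the phenol O–Si bond are cut. All of these are routine; the only demand is that 4 be used fresh.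

## Other disconnections considered

Alternative 1: The cut removes both hydroxymethyl carbons at once (C3–C3a and C4–C4a) and leads back to the C2-symmetric bis(stannylmethyl) ether A2 of an (E,E)-diene diol. In the forward step n-BuLi would exchange tin for lithium at both O–CH2–Sn groups of A2. Each lithiomethyl ether would then undergo a [2,3] shift through a five-membered envelope, transferring the carbinol configuration to C3 and C4 and giving diol A1.
- In its favour: it uses the C2 symmetry fully, installs both arms and the C3/C4 trans relationship in one operation, and needs no diazo compound or precious metal.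
- Against it here: A1 has neither ring A nor the benzylic stereocentres; C2 and C5 are still styrene carbons. Two electron-rich styrenes would have to be cleaved oxidatively, the resulting aryl ketones reduced, and O1 bridged between two ionisable benzylic carbons. That closure tends toward the aryl/arm-trans isomers, the opposite of what 18 needs. Stoichiometric tin is a further cost.
- Comparison: for C3/C4 the pericyclic step is the equal of the chosen plan, and in predictability of mechanism it is the better. On structure it solves the easier half and leaves the two cis benzylic centres uncontrolled. On step economy it needs at least five operations after the key step, against two after step 10.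

Alternative 2: The cut is at the two aryl–ring bonds (C2–aryl, C5–aryl) and leads back to the trans bis(quinolin-8-yl) amide A4 and aryl iodide A5. In the forward step, under Pd(OAc)2 and AgOAc, each amide would direct cyclopalladation of the cis β-C–H bond at C2 or C5 through a five-membered palladacycle. Oxidative addition of A5 (to tetravalent palladium) and reductive elimination would give A3.
- In its favour: each aryl group must end cis to its directing carboxamide, so 2,3-cis and 4,5-cis follow from the mechanism, and the trans diamide makes the aryl rings trans. Ring A is present from the start and both aryl groups enter in one flask. This stereochemical guarantee at C2 and C5 is better than the catalyst-dependent cis selectivity of the chosen plan, and the step count is lower, which is also better.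
- Against it here: the key step creates no absolute configuration, so A4 must be resolved or made by a separate asymmetric synthesis. The twofold arylation must go to completion at two hindered sites near 110 °C, where the strained centres α to the amides can epimerise. Two hindered secondary amides must finally be activated and reduced to CH2OH at exactly those centres.
- Comparison: structure and step economy favour this alternative. The chosen plan is stronger on the source of absolute configuration (a recoverable auxiliary) and on the mildness of everything that follows ring formation.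

Key step: step 10

Assumptions: compounds 5 and 6 and both antipodes of the tert-leucinate dirhodium catalyst are bought; the (R)-ligand catalyst is taken to be the antipode matched to the C4/C5 centres of 15, to be confirmed against its antipode on small scale.
Abbreviations in names: Ar = 3-methoxy-4-[(triisopropylsilyl)oxy]phenyl; TIPS = triisopropylsilyl.

## Route

Step 1
Reactants: 1 vanillin (4-hydroxy-3-methoxybenzaldehyde)
Product: 2 3-methoxy-4-[(triisopropylsilyl)oxy]benzaldehyde
Conditions: TIPSCl (1.1 equiv), imidazole (2 equiv), DMF, rt
Reagents that add atoms: chlorotriisopropylsilane, CC(C)[Si](Cl)(C(C)C)C(C)C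
Why: Imidazole-promoted O-silylation of the phenol; the aryl silyl ether should survive every later step and leave with fluoride at the end together with the aliphatic silyl ether, so no hydrogenolysis is needed near the benzylic ring C–O bonds.

Step 2
Reactants: 2 3-methoxy-4-[(triisopropylsilyl)oxy]benzaldehyde
Product: 3 {3-methoxy-4-[(triisopropylsilyl)oxy]phenyl}methanol
Conditions: NaBH4, THF/MeOH, 0 °C
Reagents that add atoms: none
Why: Borohydride reduction of an aryl aldehyde to the benzylic alcohol; the aryl silyl ether is stable at 0 °C for the short reaction time.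

Step 3
Reactants: 3 {3-methoxy-4-[(triisopropylsilyl)oxy]phenyl}methanol
Product: 4 {3-methoxy-4-[(triisopropylsilyl)oxy]phenyl}methyl 2,2,2-trichloroacetimidate
Conditions: Cl3CCN (1.5 equiv), DBU (0.1 equiv), CH2Cl2, 0 °C; filtered through Et3N-treated silica and used at once
Reagents that add atoms: trichloroacetonitrile, N#CC(Cl)(Cl)Cl
Why: Base-catalysed addition of the alkoxide to the nitrile (trichloroacetimidate formation); the electron-rich benzylic imidate is acid-labile and is therefore not stored.

Step 4
Reactants: 5 4-tert-butoxy-4-oxobutanoic acid (mono-tert-butyl succinate); 6 (4S)-4-benzyl-1,3-oxazolidin-2-one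
Product: 8 tert-butyl 4-[(4S)-4-benzyl-2-oxo-1,3-oxazolidin-3-yl]-4-oxobutanoate, via mixed pivalic anhydride 7 (not isolated)
Conditions: PivCl, Et3N, THF, −20 °C; then LiCl, 6, −20 °C → rt
Reagents that add atoms: none
Why: Mixed-anhydride N-acylation of the oxazolidinone; the nitrogen attacks the unhindered succinyl carbonyl of the anhydride and not the pivaloyl carbonyl, and the tert-butyl ester is inert.

Step 5
Reactants: 8 tert-butyl 4-[(4S)-4-benzyl-2-oxo-1,3-oxazolidin-3-yl]-4-oxobutanoate; 2 3-methoxy-4-[(triisopropylsilyl)oxy]benzaldehyde
Product: 10 tert-butyl (3R,4S)-4-Ar-3-{[(4S)-4-benzyl-2-oxo-1,3-oxazolidin-3-yl]carbonyl}-4-hydroxybutanoate, via trimethylsilyl ether 9 (not isolated)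
Conditions: MgCl2 (0.2 equiv), Et3N (2 equiv), TMSCl (1.5 equiv), EtOAc, rt; then 1 M HCl/THF, 0 °C
Reagents that add atoms: none
Why: MgCl2-catalysed direct anti-aldol of an N-acyl oxazolidinone (soft enolisation); the chelated Z-enolate should be attacked on the face away from the benzyl group, as in alkylations of this auxiliary, fixing C3 as R, and the boat-like arrangement with silyl trapping of the aldolate should place the ester side chain and oxygen anti, fixing C4 as S (the future C4 and C5 of ring A). In-situ O-silylation turns the metal over and prevents retro-aldol and lactonisation; brief cold dilute acid then frees the hydroxyl.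

Step 6
Reactants: 10 tert-butyl (3R,4S)-4-Ar-3-{[(4S)-4-benzyl-2-oxo-1,3-oxazolidin-3-yl]carbonyl}-4-hydroxybutanoate; 4 {3-methoxy-4-[(triisopropylsilyl)oxy]phenyl}methyl 2,2,2-trichloroacetimidate
Product: 11 tert-butyl (3R,4S)-4-Ar-4-(Ar-methoxy)-3-{[(4S)-4-benzyl-2-oxo-1,3-oxazolidin-3-yl]carbonyl}butanoate
Conditions: 4 (2 equiv), CSA (0.1 equiv), CH2Cl2, 0 °C → rt
Reagents that add atoms: none
Why: Acid-catalysed trichloroacetimidate O-alkylation; the stabilised aryl-methyl cation is captured by the secondary hydroxyl under conditions that avoid the retro-aldol and lactonisation a basic Williamson etherification would cause. The imidate ionises at far lower acidity than the C5–O bond, which is further deactivated by the β-acyl group, so the stereocentres should be untouched.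

Step 7
Reactants: 11 tert-butyl (3R,4S)-4-Ar-4-(Ar-methoxy)-3-{[(4S)-4-benzyl-2-oxo-1,3-oxazolidin-3-yl]carbonyl}butanoate
Product: 12 tert-butyl (3S,4S)-4-Ar-4-(Ar-methoxy)-3-(hydroxymethyl)butanoate
Conditions: LiBH4 (1.5 equiv), MeOH (1.5 equiv), Et2O, 0 °C; aq. NH4Cl
Reagents that add atoms: none
Why: Reductive cleavage of the N-acyl oxazolidinone to the primary alcohol with release of the auxiliary; LiBH4 does not reduce a tert-butyl ester and the new γ-alkoxide does not lactonise onto it at 0 °C, which is why the ester is tert-butyl (the descriptor at C3 changes to S only through the priority rules).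

Step 8
Reactants: 12 tert-butyl (3S,4S)-4-Ar-4-(Ar-methoxy)-3-(hydroxymethyl)butanoate
Product: 13 tert-butyl (3S,4S)-4-Ar-4-(Ar-methoxy)-3-{[(triisopropylsilyl)oxy]methyl}butanoate
Conditions: TIPSCl, imidazole, DMAP (cat.), DMF, rt
Reagents that add atoms: chlorotriisopropylsilane, CC(C)[Si](Cl)(C(C)C)C(C)C
Why: O-silylation of the primary alcohol; a silyl ether offers the later carbenoid no activated C–H bond in a 1,5 relationship and is removed with the aryl silyl ethers.

Step 9
Reactants: 13 tert-butyl (3S,4S)-4-Ar-4-(Ar-methoxy)-3-{[(triisopropylsilyl)oxy]methyl}butanoate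
Product: 15 tert-butyl (3S,4S)-4-Ar-4-(Ar-methoxy)-2-diazo-3-{[(triisopropylsilyl)oxy]methyl}butanoate, via trifluoroacetyl ester 14 (not isolated)
Conditions: LiN(i-Pr)2 (1.2 equiv), THF, −78 °C; CF3CO2CH2CF3 (1.3 equiv), −78 °C; then p-ABSA (1.5 equiv), Et3N (1.5 equiv), H2O (1 equiv), MeCN, rt
Reagents that add atoms: 4-acetamidobenzenesulfonyl azide (p-ABSA), CC(=O)Nc1ccc(cc1)S(=O)(=O)N=[N+]=[N-]
Why: Claisen-type C-trifluoroacetylation of the ester enolate, then deacylative (Regitz-type) diazo transfer in which the trifluoroacetyl group leaves on the sulfonamide nitrogen; only C2 is deprotonated, so the C3/C4 stereocentres are not at risk, and tert-butyl ester enolates do not self-condense.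

Step 10
Reactants: 15 tert-butyl (3S,4S)-4-Ar-4-(Ar-methoxy)-2-diazo-3-{[(triisopropylsilyl)oxy]methyl}butanoate
Product: 16 tert-butyl (2S,3R,4S,5S)-2,5-di-Ar-4-{[(triisopropylsilyl)oxy]methyl}oxolane-3-carboxylate
Conditions: Rh2(R-PTTL)4 (dirhodium tetrakis[N-phthaloyl-(R)-tert-leucinate], 2 mol %), toluene, −78 → −40 °C, slow addition of 15
Reagents that add atoms: none
Why: The diazo ester binds an axial site of the dirhodium core (rhodium divalent throughout), loses N2 and gives an electrophilic carbenoid at C3, which inserts into a benzylic O–CH2 bond through a three-centre, hydride-transfer-like transition state; the closest known reaction type is the dirhodium carboxylate-catalysed intramolecular 1,5 C–H insertion of α-alkyl-α-diazo esters, which gives cis-2-arylcyclopentane carboxylates and, next to an ether oxygen, oxolanes. Ring A closes by 1,5-insertion, a five-membered ring formed through a chair-like six-centre array that includes the migrating hydrogen. C2 is created with retention by replacing one of the two diastereotopic benzylic hydrogens, and the choice between them is governed by the phthalimido wall of the tert-leucinate ligands, which in this catalyst class places the aryl group cis to the ester. C3 is set by the face of the carbenoid that the C–H bond reaches, and the C4 stereocentre controls it: the ester should take the position trans to the C4 silyloxymethyl arm to avoid eclipsing it in the forming ring. The (R)-ligand antipode is specified so that catalyst preference and substrate preference coincide. The step needs insertion at O–CH2 and not a 1,2-hydride shift from C4–H, attack on the C5 arene or ylide formation: the target C–H bond is activated by O1 and by an electron-rich arene, C4–H is inductively deactivated by two β-oxygen substituents, only strained four-membered oxonium ylides are within reach, and bulky carboxylate ligands at low temperature are the conditions known to suppress the hydride shift.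

Step 11
Reactants: 16 tert-butyl (2S,3R,4S,5S)-2,5-di-Ar-4-{[(triisopropylsilyl)oxy]methyl}oxolane-3-carboxylate
Product: 17 [(2S,3S,4S,5S)-2,5-di-Ar-4-{[(triisopropylsilyl)oxy]methyl}oxolan-3-yl]methanol
Conditions: LiAlH4, THF, 0 °C, directly after step 10; aq. KNaC4H4O6 work-up
Reagents that add atoms: none
Why: LiAlH4 reduction of the ester to the primary alcohol; hydride addition is faster than enolisation, so C3 is converted into a non-epimerisable centre (its descriptor changes to S only through the priority rules), and any partial loss of an aryl silyl group would be harmless because step 12 removes them all.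

Step 12
Reactants: 17 [(2S,3S,4S,5S)-2,5-di-Ar-4-{[(triisopropylsilyl)oxy]methyl}oxolan-3-yl]methanol
Product: 18 Eduesmine, 4,4'-[(2S,3S,4S,5S)-3,4-bis(hydroxymethyl)oxolane-2,5-diyl]bis(2-methoxyphenol)
Conditions: Bu4NF (3.5 equiv), AcOH (3.5 equiv), THF, 0 °C → rt
Reagents that add atoms: none
Why: Fluoride-mediated cleavage of the three Si–O bonds; the acetic acid buffer keeps the phenols protonated so that ring A cannot open through a quinone methide, and no acid strong enough to ionise the benzylic ethers is present.

## Compound list

1 | vanillin (4-hydroxy-3-methoxybenzaldehyde) | COc1cc(C=O)ccc1O | starting material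
2 | 3-methoxy-4-[(triisopropylsilyl)oxy]benzaldehyde | COc1cc(C=O)ccc1O[Si](C(C)C)(C(C)C)C(C)C | intermediate
3 | {3-methoxy-4-[(triisopropylsilyl)oxy]phenyl}methanol | COc1cc(CO)ccc1O[Si](C(C)C)(C(C)C)C(C)C | intermediate
4 | {3-methoxy-4-[(triisopropylsilyl)oxy]phenyl}methyl 2,2,2-trichloroacetimidate | COc1cc(COC(=N)C(Cl)(Cl)Cl)ccc1O[Si](C(C)C)(C(C)C)C(C)C | intermediate
5 | 4-tert-butoxy-4-oxobutanoic acid (mono-tert-butyl succinate) | CC(C)(C)OC(=O)CCC(=O)O | starting material
6 | (4S)-4-benzyl-1,3-oxazolidin-2-one | O=C1OC[C@H](Cc2ccccc2)N1 | starting material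
7 | 4-tert-butoxy-4-oxobutanoic pivalic anhydride (formed in the flask, not isolated) | CC(C)(C)OC(=O)CCC(=O)OC(=O)C(C)(C)C | intermediate
8 | tert-butyl 4-[(4S)-4-benzyl-2-oxo-1,3-oxazolidin-3-yl]-4-oxobutanoate | CC(C)(C)OC(=O)CCC(=O)N1[C@@H](Cc2ccccc2)COC1=O | intermediate
9 | tert-butyl (3R,4S)-4-Ar-3-{[(4S)-4-benzyl-2-oxo-1,3-oxazolidin-3-yl]carbonyl}-4-[(trimethylsilyl)oxy]butanoate (formed in the flask, not isolated) | CC(C)(C)OC(=O)C[C@@H](C(=O)N1[C@@H](Cc2ccccc2)COC1=O)[C@H](O[Si](C)(C)C)c1ccc(O[Si](C(C)C)(C(C)C)C(C)C)c(OC)c1 | intermediate
10 | tert-butyl (3R,4S)-4-Ar-3-{[(4S)-4-benzyl-2-oxo-1,3-oxazolidin-3-yl]carbonyl}-4-hydroxybutanoate | CC(C)(C)OC(=O)C[C@@H](C(=O)N1[C@@H](Cc2ccccc2)COC1=O)[C@H](O)c1ccc(O[Si](C(C)C)(C(C)C)C(C)C)c(OC)c1 | intermediate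
11 | tert-butyl (3R,4S)-4-Ar-4-(Ar-methoxy)-3-{[(4S)-4-benzyl-2-oxo-1,3-oxazolidin-3-yl]carbonyl}butanoate | CC(C)(C)OC(=O)C[C@@H](C(=O)N1[C@@H](Cc2ccccc2)COC1=O)[C@H](OCc1ccc(O[Si](C(C)C)(C(C)C)C(C)C)c(OC)c1)c1ccc(O[Si](C(C)C)(C(C)C)C(C)C)c(OC)c1 | intermediate
12 | tert-butyl (3S,4S)-4-Ar-4-(Ar-methoxy)-3-(hydroxymethyl)butanoate | CC(C)(C)OC(=O)C[C@@H](CO)[C@H](OCc1ccc(O[Si](C(C)C)(C(C)C)C(C)C)c(OC)c1)c1ccc(O[Si](C(C)C)(C(C)C)C(C)C)c(OC)c1 | intermediate
13 | tert-butyl (3S,4S)-4-Ar-4-(Ar-methoxy)-3-{[(triisopropylsilyl)oxy]methyl}butanoate | CC(C)(C)OC(=O)C[C@@H](CO[Si](C(C)C)(C(C)C)C(C)C)[C@H](OCc1ccc(O[Si](C(C)C)(C(C)C)C(C)C)c(OC)c1)c1ccc(O[Si](C(C)C)(C(C)C)C(C)C)c(OC)c1 | intermediate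
14 | tert-butyl (3S,4S)-4-Ar-4-(Ar-methoxy)-2-(trifluoroacetyl)-3-{[(triisopropylsilyl)oxy]methyl}butanoate (C2 epimers, formed in the flask, not isolated) | CC(C)(C)OC(=O)C(C(=O)C(F)(F)F)[C@@H](CO[Si](C(C)C)(C(C)C)C(C)C)[C@H](OCc1ccc(O[Si](C(C)C)(C(C)C)C(C)C)c(OC)c1)c1ccc(O[Si](C(C)C)(C(C)C)C(C)C)c(OC)c1 | intermediate
15 | tert-butyl (3S,4S)-4-Ar-4-(Ar-methoxy)-2-diazo-3-{[(triisopropylsilyl)oxy]methyl}butanoate | CC(C)(C)OC(=O)C(=[N+]=[N-])[C@@H](CO[Si](C(C)C)(C(C)C)C(C)C)[C@H](OCc1ccc(O[Si](C(C)C)(C(C)C)C(C)C)c(OC)c1)c1ccc(O[Si](C(C)C)(C(C)C)C(C)C)c(OC)c1 | intermediate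
16 | tert-butyl (2S,3R,4S,5S)-2,5-di-Ar-4-{[(triisopropylsilyl)oxy]methyl}oxolane-3-carboxylate | COc1cc(ccc1O[Si](C(C)C)(C(C)C)C(C)C)[C@H]3O[C@H](c4ccc(O[Si](C(C)C)(C(C)C)C(C)C)c(OC)c4)[C@H](CO[Si](C(C)C)(C(C)C)C(C)C)[C@H]3C(=O)OC(C)(C)C | intermediate
17 | [(2S,3S,4S,5S)-2,5-di-Ar-4-{[(triisopropylsilyl)oxy]methyl}oxolan-3-yl]methanol | COc1cc(ccc1O[Si](C(C)C)(C(C)C)C(C)C)[C@H]3O[C@H](c4ccc(O[Si](C(C)C)(C(C)C)C(C)C)c(OC)c4)[C@H](CO[Si](C(C)C)(C(C)C)C(C)C)[C@H]3CO | intermediate
18 | Eduesmine, 4,4'-[(2S,3S,4S,5S)-3,4-bis(hydroxymethyl)oxolane-2,5-diyl]bis(2-methoxyphenol) | COc1cc([C@H]2O[C@H](c3ccc(O)c(OC)c3)[C@H](CO)[C@H]2CO)ccc1O | target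

## Step count and least certain steps

Total: 12 steps. Longest linear sequence: 10 steps (1 → 2 → 3 → 4 → 11 → 12 → 13 → 15 → 16 → 17 → 18, i.e. steps 1, 2, 3, 6, 7, 8, 9, 10, 11, 12).

Step 10 (key step). The most likely failure is a 1,2-hydride shift from the tertiary C4–H to the carbenoid carbon, which would give the unsaturated ester and destroy the C4 centre. Next in likelihood are poor discrimination between the two benzylic hydrogens (wrong C2 configuration if catalyst and substrate preferences are mismatched) and electrophilic attack of the carbenoid on the ortho position of the C5 aryl ring.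

Step 5. Likely failures are incomplete anti or facial selectivity (the ester side chain can compete for magnesium) and slow addition to the electron-rich aldehyde, allowing silylated imide to accumulate. The fallback replaces aldol plus etherification by an anti-selective enolate addition to an acetal; it sets out from 2, 3 and 5 and returns at 12.
- Aldehyde 2 and alcohol 3 (2.2 equiv; PPTS cat., 4 Å sieves, toluene) would give the bis(aryl-methyl) acetal F1.
- Acid 5 would be coupled (DCC, DMAP) with (4S)-4-isopropyl-1,3-thiazolidine-2-thione to give the N-acyl thiazolidinethione F2.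
- The titanium enolate of F2 (TiCl4, i-Pr2NEt, CH2Cl2, −78 °C) would add to the oxocarbenium ion released from F1 by SnCl4, giving the anti β-alkoxy adduct F3 with the ether already in place.
- NaBH4 in THF/H2O would cleave the auxiliary to give 12.

Step 6. Likely failures are ionisation of the C5–O bond under the acid catalyst (epimerisation at C5 or lactonisation), rearrangement of the imidate to the N-benzyl trichloroacetamide, and self-alkylation of the electron-rich arene. The fallback forms the ether bond by reductive etherification instead of benzyl-cation transfer; it sets out from 9 and returns at 11. Silyl ether 9 would be isolated by a non-aqueous work-up of step 5 and treated with aldehyde 2, Et3SiH and catalytic TMSOTf in CH2Cl2 at −78 °C. The mixed silyl acetal would collapse to an oxocarbenium ion, which the silane would reduce to 11; no new compound is involved. Its own risk is over-reduction of the benzylic ether, so the temperature must stay low.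

Step 9. Likely failures are incomplete C-acylation of the hindered, β-branched enolate, O-acylation, and retro-Claisen loss of the trifluoroacetyl group before transfer, returning 13. The fallback introduces nitrogen as an azide; it sets out from 13 and returns at 15. The potassium enolate of 13 (KN(SiMe3)2, THF, −78 °C) would be treated with 2,4,6-triisopropylbenzenesulfonyl azide and quenched with AcOH to give the α-azido ester F4 (both C2 epimers are usable). N-succinimidyl 3-(diphenylphosphino)propanoate, then aqueous NaHCO3, would convert the azide into the diazo group through an acyl triazene that fragments to 15.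

## Further compounds

F1 | step 5 | bis(Ar-methyl) acetal of 3-methoxy-4-[(triisopropylsilyl)oxy]benzaldehyde | COc1cc(C(OCc2ccc(O[Si](C(C)C)(C(C)C)C(C)C)c(OC)c2)OCc2ccc(O[Si](C(C)C)(C(C)C)C(C)C)c(OC)c2)ccc1O[Si](C(C)C)(C(C)C)C(C)C
F2 | step 5 | tert-butyl 4-oxo-4-[(4S)-4-isopropyl-2-thioxo-1,3-thiazolidin-3-yl]butanoate | CC(C)(C)OC(=O)CCC(=O)N1[C@@H](C(C)C)CSC1=S
F3 | step 5 | tert-butyl (3R,4S)-4-Ar-4-(Ar-methoxy)-3-{[(4S)-4-isopropyl-2-thioxo-1,3-thiazolidin-3-yl]carbonyl}butanoate | CC(C)(C)OC(=O)C[C@@H](C(=O)N1[C@@H](C(C)C)CSC1=S)[C@H](OCc1ccc(O[Si](C(C)C)(C(C)C)C(C)C)c(OC)c1)c1ccc(O[Si](C(C)C)(C(C)C)C(C)C)c(OC)c1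
F0 | step 6 | none | none
F4 | step 9 | tert-butyl (3S,4S)-4-Ar-4-(Ar-methoxy)-2-azido-3-{[(triisopropylsilyl)oxy]methyl}butanoate (both C2 epimers) | CC(C)(C)OC(=O)C(N=[N+]=[N-])[C@@H](CO[Si](C(C)C)(C(C)C)C(C)C)[C@H](OCc1ccc(O[Si](C(C)C)(C(C)C)C(C)C)c(OC)c1)c1ccc(O[Si](C(C)C)(C(C)C)C(C)C)c(OC)c1
A1 | alternative 1 | (2R,3R)-2,3-bis{(1E)-1-[4-(benzyloxy)-3-methoxyphenyl]prop-1-en-1-yl}butane-1,4-diol | C/C=C(/c1ccc(OCc2ccccc2)c(OC)c1)[C@H](CO)[C@@H](CO)/C(c3ccc(OCc4ccccc4)c(OC)c3)=C\C
A2 | alternative 1 | (2R,3E,5E,7R)-3,6-bis[4-(benzyloxy)-3-methoxyphenyl]-2,7-bis[(tributylstannyl)methoxy]octa-3,5-diene | C[C@@H](OC[Sn](CCCC)(CCCC)CCCC)/C(c1ccc(OCc2ccccc2)c(OC)c1)=C/C=C(c1ccc(OCc2ccccc2)c(OC)c1)/[C@@H](C)OC[Sn](CCCC)(CCCC)CCCC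
A3 | alternative 2 | (2S,3R,4R,5S)-2,5-bis[4-(benzyloxy)-3-methoxyphenyl]-N3,N4-di(quinolin-8-yl)oxolane-3,4-dicarboxamide | COc1cc(ccc1OCc2ccccc2)[C@H]3O[C@H](c4ccc(OCc5ccccc5)c(OC)c4)[C@H](C(=O)Nc6cccc7cccnc67)[C@H]3C(=O)Nc8cccc9cccnc89
A4 | alternative 2 | (3R,4R)-N3,N4-di(quinolin-8-yl)oxolane-3,4-dicarboxamide | C1OC[C@H](C(=O)Nc2cccc3cccnc23)[C@H]1C(=O)Nc1cccc2cccnc12
A5 | alternative 2 | 1-(benzyloxy)-4-iodo-2-methoxybenzene | COc1cc(I)ccc1OCc1ccccc1
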